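The chain is numbered C1 (alkyne CH) to C15. Everything rests on the C7–C8 disconnection: oxirane carbon C7 is carried as the terminus of a C6≡C7 alkyne, and methylene C8 as the CH2 of a C8/C9 oxirane on the side arm of the C10–C13 oxolane. One operation, lithium acetylide attack on the BF3-activated oxirane, joins the C1–C7 skipped enediyne to the bromo-oxolane, reverses the polarity of C7 and unveils the C9 hydroxyl. That hydroxyl then directs the cis-epoxidation of the derived Z-alkene and is finally replaced by bromine. The precursor pair is a TIPS-capped hept-3-ene-1,6-diyne and an oxiranyl bromo-oxolane.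

Key step: step 13

Assumption: in step 6 the catalyst antipode is the one that delivers (2S)-2-chlorobutanal (the (2R,5R) catalyst is written), and 10 is used at once as a cold solution because it is volatile and configurationally labile.

Step 1
Reactants: 1 3-[tri(propan-2-yl)silyl]prop-2-ynal
Product: 2 ethyl (2E)-5-[tri(propan-2-yl)silyl]pent-2-en-4-ynoate
Conditions: (EtO)2P(O)CH2CO2Et, NaH, THF, 0 °C
Reagents that add atoms: triethyl phosphonoacetate, CCOC(=O)CP(=O)(OCC)OCC
Why: Horner–Wadsworth–Emmons olefination of the ynal with the stabilised phosphonate anion should give the (E)-enoate, which sets the C3=C4 geometry.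

Step 2
Reactants: 2 ethyl (2E)-5-[tri(propan-2-yl)silyl]pent-2-en-4-ynoate
Product: 3 (2E)-5-[tri(propan-2-yl)silyl]pent-2-en-4-yn-1-ol
Conditions: DIBAL-H (2.2 equiv), CH2Cl2, −78 °C; aq. Rochelle salt
Reagents that add atoms: none
Why: DIBAL-H should reduce the conjugated ester by 1,2-hydride addition to the allylic alcohol without touching the silylalkyne or the E-alkene.

Step 3
Reactants: 3 (2E)-5-[tri(propan-2-yl)silyl]pent-2-en-4-yn-1-ol
Product: 4 [(3E)-5-bromopent-3-en-1-yn-1-yl]tri(propan-2-yl)silane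
Conditions: CBr4, PPh3, CH2Cl2, 0 °C
Reagents that add atoms: carbon tetrabromide, BrC(Br)(Br)Br
Why: The Appel reaction should convert the primary allylic alcohol into the bromide by SN2 displacement of the oxyphosphonium ion under neutral conditions that leave the E-enyne intact.

Step 4
Reactants: 4 [(3E)-5-bromopent-3-en-1-yn-1-yl]tri(propan-2-yl)silane
Product: 5 [(3E)-hept-3-ene-1,6-diyn-1-yl]tri(propan-2-yl)silane
Conditions: HC≡CMgBr (3 equiv), CuCl (10 mol %), THF, 50 °C
Reagents that add atoms: ethynylmagnesium bromide, C#C[Mg]Br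
Why: Copper(I)-catalysed alkynylation of the primary allylic bromide should proceed by SN2 substitution at CH2 (C5), which keeps the alkene conjugated and E and gives the skipped enyne with a free C7–H.

Step 5
Reactants: 6 methyl (4S)-2,2-dimethyl-1,3-dioxolane-4-carboxylate
Product: 8 1-[(4S)-2,2-dimethyl-1,3-dioxolan-4-yl]ethan-1-one, via Weinreb amide 7 (not isolated)
Conditions: MeNHOMe·HCl, i-PrMgCl, THF, −20 °C; then MeMgBr, 0 °C; aq. NH4Cl
Reagents that add atoms: methylmagnesium bromide, C[Mg]Br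
Why: Weinreb ketone synthesis, in which the chelated tetrahedral adduct of the N-methoxy-N-methylamide stops the Grignard addition at the methyl ketone, should leave the alkoxy stereocentre (later C9) untouched.

Step 6
Reactants: 9 butanal
Product: 10 (2S)-2-chlorobutanal
Conditions: NCS, (2R,5R)-2,5-diphenylpyrrolidine (10 mol %), CH2Cl2, 0 °C → rt
Reagents that add atoms: N-chlorosuccinimide, ClN1C(=O)CCC1=O
Why: Enamine-catalysed α-chlorination, with the C2-symmetric pyrrolidine shielding one enamine face, should set the chlorine-bearing centre (later C13) as S.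

Step 7
Reactants: 8 1-[(4S)-2,2-dimethyl-1,3-dioxolan-4-yl]ethan-1-one; 10 (2S)-2-chlorobutanal
Product: 12 (3R,4S)-4-chloro-1-[(4S)-2,2-dimethyl-1,3-dioxolan-4-yl]-3-hydroxyhexan-1-one, via lithium enolate 11 (not isolated)
Conditions: LDA, THF, −78 °C; then 10, −78 °C; aq. NH4Cl
Reagents that add atoms: none
Why: Lithium aldol addition of the kinetic methyl ketone enolate to the α-chloroaldehyde should be 1,2-anti selective, because attack occurs anti to the C–Cl bond in the dipole-minimised conformation, which sets C12 as R.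

Step 8
Reactants: 12 (3R,4S)-4-chloro-1-[(4S)-2,2-dimethyl-1,3-dioxolan-4-yl]-3-hydroxyhexan-1-one
Product: 13 (1R,3R,4S)-4-chloro-1-[(4S)-2,2-dimethyl-1,3-dioxolan-4-yl]hexane-1,3-diol
Conditions: Me4NBH(OAc)3, MeCN–AcOH, −40 → −20 °C
Reagents that add atoms: none
Why: Evans–Saksena reduction, in which the C12-bound acetoxyborohydride delivers hydride intramolecularly through a chair, should give the 1,3-anti diol and so set C10 as R.

Step 9
Reactants: 13 (1R,3R,4S)-4-chloro-1-[(4S)-2,2-dimethyl-1,3-dioxolan-4-yl]hexane-1,3-diol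
Product: 14 (2R,3R,5R)-5-[(4S)-2,2-dimethyl-1,3-dioxolan-4-yl]-2-ethyloxolan-3-ol
Conditions: AgOTf, Ag2O, THF, rt → 50 °C
Reagents that add atoms: none
Why: Silver(I)-assisted intramolecular etherification, in which the C10 hydroxyl displaces chloride at C13 by 5-exo-tet SN2 with inversion, should give the all-cis oxolane with C13 now R.

Step 10
Reactants: 14 (2R,3R,5R)-5-[(4S)-2,2-dimethyl-1,3-dioxolan-4-yl]-2-ethyloxolan-3-ol
Product: 15 (4S)-4-[(2R,4S,5R)-4-bromo-5-ethyloxolan-2-yl]-2,2-dimethyl-1,3-dioxolane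
Conditions: CBr4, (n-Oct)3P, toluene, 70 °C
Reagents that add atoms: carbon tetrabromide, BrC(Br)(Br)Br
Why: Appel bromination should proceed by SN2 attack of bromide on the oxyphosphonium ion from the open face opposite the three cis substituents, inverting C12 to the S bromide trans to ethyl.

Step 11
Reactants: 15 (4S)-4-[(2R,4S,5R)-4-bromo-5-ethyloxolan-2-yl]-2,2-dimethyl-1,3-dioxolane
Product: 16 (1S)-1-[(2R,4S,5R)-4-bromo-5-ethyloxolan-2-yl]ethane-1,2-diol
Conditions: AcOH–H2O (4:1), 40 °C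
Reagents that add atoms: none
Why: Acid-catalysed acetal hydrolysis should release the 1,2-diol while the secondary bromide and the oxolane are inert to aqueous acetic acid.

Step 12
Reactants: 16 (1S)-1-[(2R,4S,5R)-4-bromo-5-ethyloxolan-2-yl]ethane-1,2-diol
Product: 18 (2R,3S,5R)-3-bromo-2-ethyl-5-[(2S)-oxiran-2-yl]oxolane, via primary tosylate 17 (not isolated)
Conditions: TsCl, Bu2SnO (2 mol %), Et3N, CH2Cl2, rt; then K2CO3, MeOH, 0 °C
Reagents that add atoms: none
Why: Tin-catalysed sulfonylation should select the primary hydroxyl, and base then closes the oxirane by 3-exo-tet displacement at C8, so the C9–O bond and its S configuration are untouched.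

Step 13
Reactants: 5 [(3E)-hept-3-ene-1,6-diyn-1-yl]tri(propan-2-yl)silane; 18 (2R,3S,5R)-3-bromo-2-ethyl-5-[(2S)-oxiran-2-yl]oxolane
Product: 20 (1S,6E)-1-[(2R,4S,5R)-4-bromo-5-ethyloxolan-2-yl]-9-[tri(propan-2-yl)silyl]non-6-ene-3,8-diyn-1-ol, via lithium acetylide 19 (not isolated)
Conditions: n-BuLi, THF, −78 °C; BF3·OEt2, then 18, −78 °C; aq. NH4Cl
Reagents that add atoms: none
Why: n-BuLi removes the terminal C7–H of 5, and the lithium acetylide 19, in the presence of BF3·OEt2, attacks the Lewis-acid-activated oxirane 18 by SN2 at its terminal CH2 (C8), which forms C7–C8 and releases the C9 alkoxide. The closest known reaction type is the Yamaguchi–Hirao alkynylation of epoxides. No ring is closed and no stereocentre is created: C9 keeps its S configuration because its C–O bond is not broken, and C10, C12 and C13 are spectators. The step needs regioselectivity for C8 over C9, which the unhindered primary carbon and the inductive deactivation of C9 by the adjacent oxolane oxygen should secure. It also needs metalation at C7 and not at the doubly activated C5 methylene or at C1, which the much higher kinetic acidity of the sp C–H at −78 °C and the TIPS cap on C1 should secure, while the secondary C12 bromide is inert to the acetylide at this temperature.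

Step 14
Reactants: 20 (1S,6E)-1-[(2R,4S,5R)-4-bromo-5-ethyloxolan-2-yl]-9-[tri(propan-2-yl)silyl]non-6-ene-3,8-diyn-1-ol
Product: 21 (1S,3Z,6E)-1-[(2R,4S,5R)-4-bromo-5-ethyloxolan-2-yl]-9-[tri(propan-2-yl)silyl]nona-3,6-dien-8-yn-1-ol
Conditions: H2 (1 atm), Lindlar catalyst, quinoline, EtOAc, rt
Reagents that add atoms: none
Why: Lindlar semihydrogenation should add H2 syn to the internal C6≡C7 alkyne to give the Z-alkene, while the hindered TIPS-capped alkyne and the C–Br bond are not reduced on the poisoned catalyst.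

Step 15
Reactants: 21 (1S,3Z,6E)-1-[(2R,4S,5R)-4-bromo-5-ethyloxolan-2-yl]-9-[tri(propan-2-yl)silyl]nona-3,6-dien-8-yn-1-ol
Product: 22 (1S)-1-[(2R,4S,5R)-4-bromo-5-ethyloxolan-2-yl]-2-[(2R,3S)-3-{(2E)-5-[tri(propan-2-yl)silyl]pent-2-en-4-yn-1-yl}oxiran-2-yl]ethan-1-ol
Conditions: VO(acac)2 (5 mol %), t-BuOOH, CH2Cl2, 0 °C → rt
Reagents that add atoms: tert-butyl hydroperoxide, CC(C)(C)OO
Why: Hydroxyl-directed vanadium-catalysed epoxidation of the Z-homoallylic alcohol should pass through a chair-like vanadate with the oxolanyl group equatorial and the alkene rotamer fixed by A(1,3) strain, so oxygen is delivered syn to the C9 hydroxyl and the cis-epoxide forms as 6S,7R, while the remote, alkyne-conjugated C3=C4 alkene is not directed.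

Step 16
Reactants: 22 (1S)-1-[(2R,4S,5R)-4-bromo-5-ethyloxolan-2-yl]-2-[(2R,3S)-3-{(2E)-5-[tri(propan-2-yl)silyl]pent-2-en-4-yn-1-yl}oxiran-2-yl]ethan-1-ol
Product: 23 (1R)-1-[(2R,4S,5R)-4-bromo-5-ethyloxolan-2-yl]-2-[(2R,3S)-3-{(2E)-5-[tri(propan-2-yl)silyl]pent-2-en-4-yn-1-yl}oxiran-2-yl]ethyl 4-nitrobenzoate
Conditions: 4-O2NC6H4CO2H, PPh3, DIAD, toluene, 0 °C → rt
Reagents that add atoms: 4-nitrobenzoic acid, O=C(O)c1ccc(cc1)[N+](=O)[O-]
Why: The Mitsunobu reaction should displace the activated C9 oxygen by SN2 and invert C9 from S to R, which places the oxygen anti to the epoxide oxygen as the later inverting bromination requires.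

Step 17
Reactants: 23 (1R)-1-[(2R,4S,5R)-4-bromo-5-ethyloxolan-2-yl]-2-[(2R,3S)-3-{(2E)-5-[tri(propan-2-yl)silyl]pent-2-en-4-yn-1-yl}oxiran-2-yl]ethyl 4-nitrobenzoate
Product: 24 (1R)-1-[(2R,4S,5R)-4-bromo-5-ethyloxolan-2-yl]-2-[(2R,3S)-3-{(2E)-5-[tri(propan-2-yl)silyl]pent-2-en-4-yn-1-yl}oxiran-2-yl]ethan-1-ol
Conditions: K2CO3 (cat.), MeOH, 0 °C
Reagents that add atoms: none
Why: Base-catalysed transesterification should remove the electron-poor benzoate by acyl–oxygen cleavage, so the inverted C9 configuration is kept and the epoxide, bromide and silylalkyne are untouched.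

Step 18
Reactants: 24 (1R)-1-[(2R,4S,5R)-4-bromo-5-ethyloxolan-2-yl]-2-[(2R,3S)-3-{(2E)-5-[tri(propan-2-yl)silyl]pent-2-en-4-yn-1-yl}oxiran-2-yl]ethan-1-ol
Product: 25 {(3E)-5-[(2S,3R)-3-{(2S)-2-bromo-2-[(2R,4S,5R)-4-bromo-5-ethyloxolan-2-yl]ethyl}oxiran-2-yl]pent-3-en-1-yn-1-yl}tri(propan-2-yl)silane
Conditions: CBr4, (n-Oct)3P, pyridine, toluene, 60 °C
Reagents that add atoms: carbon tetrabromide, BrC(Br)(Br)Br
Why: Appel bromination with SN2 inversion at the oxyphosphonium ion should convert the 9R alcohol into the 9S bromide, the buffered conditions sparing the cis-epoxide.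

Step 19
Reactants: 25 {(3E)-5-[(2S,3R)-3-{(2S)-2-bromo-2-[(2R,4S,5R)-4-bromo-5-ethyloxolan-2-yl]ethyl}oxiran-2-yl]pent-3-en-1-yn-1-yl}tri(propan-2-yl)silane
Product: 26 (2R,3S,5R)-3-bromo-5-[(1S)-1-bromo-2-{(2R,3S)-3-[(2E)-pent-2-en-4-yn-1-yl]oxiran-2-yl}ethyl]-2-ethyloxolane
Conditions: TBAF, THF, 0 °C
Reagents that add atoms: none
Why: Fluoride-mediated protodesilylation should cleave the C(sp)–Si bond at 0 °C and unveil the terminal enyne without eliminating the secondary bromides or opening the epoxide.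

Compound list
1 | 3-[tri(propan-2-yl)silyl]prop-2-ynal | CC(C)[Si](C(C)C)(C(C)C)C#CC=O | starting material
2 | ethyl (2E)-5-[tri(propan-2-yl)silyl]pent-2-en-4-ynoate | CCOC(=O)/C=C/C#C[Si](C(C)C)(C(C)C)C(C)C | intermediate
3 | (2E)-5-[tri(propan-2-yl)silyl]pent-2-en-4-yn-1-ol | OC/C=C/C#C[Si](C(C)C)(C(C)C)C(C)C | intermediate
4 | [(3E)-5-bromopent-3-en-1-yn-1-yl]tri(propan-2-yl)silane | BrC/C=C/C#C[Si](C(C)C)(C(C)C)C(C)C | intermediate
5 | [(3E)-hept-3-ene-1,6-diyn-1-yl]tri(propan-2-yl)silane | C#CC/C=C/C#C[Si](C(C)C)(C(C)C)C(C)C | intermediate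
6 | methyl (4S)-2,2-dimethyl-1,3-dioxolane-4-carboxylate | COC(=O)[C@@H]1COC(C)(C)O1 | starting material
7 | (4S)-N-methoxy-N,2,2-trimethyl-1,3-dioxolane-4-carboxamide (Weinreb amide, not isolated) | CON(C)C(=O)[C@@H]1COC(C)(C)O1 | intermediate
8 | 1-[(4S)-2,2-dimethyl-1,3-dioxolan-4-yl]ethan-1-one | CC(=O)[C@@H]1COC(C)(C)O1 | intermediate
9 | butanal | CCCC=O | starting material
10 | (2S)-2-chlorobutanal | CC[C@H](Cl)C=O | intermediate
11 | lithium 1-[(4S)-2,2-dimethyl-1,3-dioxolan-4-yl]ethen-1-olate (lithium enolate, not isolated) | [Li]OC(=C)[C@@H]1COC(C)(C)O1 | intermediate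
12 | (3R,4S)-4-chloro-1-[(4S)-2,2-dimethyl-1,3-dioxolan-4-yl]-3-hydroxyhexan-1-one | CC[C@H](Cl)[C@H](O)CC(=O)[C@@H]1COC(C)(C)O1 | intermediate
13 | (1R,3R,4S)-4-chloro-1-[(4S)-2,2-dimethyl-1,3-dioxolan-4-yl]hexane-1,3-diol | CC[C@H](Cl)[C@H](O)C[C@@H](O)[C@@H]1COC(C)(C)O1 | intermediate
14 | (2R,3R,5R)-5-[(4S)-2,2-dimethyl-1,3-dioxolan-4-yl]-2-ethyloxolan-3-ol (all-cis) | CC1(C)OC[C@H](O1)[C@H]2C[C@@H](O)[C@@H](CC)O2 | intermediate
15 | (4S)-4-[(2R,4S,5R)-4-bromo-5-ethyloxolan-2-yl]-2,2-dimethyl-1,3-dioxolane | CC1(C)OC[C@H](O1)[C@H]2C[C@H](Br)[C@@H](CC)O2 | intermediate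
16 | (1S)-1-[(2R,4S,5R)-4-bromo-5-ethyloxolan-2-yl]ethane-1,2-diol | OC[C@H](O)[C@H]1C[C@H](Br)[C@@H](CC)O1 | intermediate
17 | (2S)-2-[(2R,4S,5R)-4-bromo-5-ethyloxolan-2-yl]-2-hydroxyethyl 4-methylbenzenesulfonate (primary tosylate, not isolated) | Cc1ccc(cc1)S(=O)(=O)OC[C@H](O)[C@H]2C[C@H](Br)[C@@H](CC)O2 | intermediate
18 | (2R,3S,5R)-3-bromo-2-ethyl-5-[(2S)-oxiran-2-yl]oxolane | C1O[C@@H]1[C@H]2C[C@H](Br)[C@@H](CC)O2 | intermediate
19 | lithium acetylide of 5, lithiated at C7 (not isolated) | [Li]C#CC/C=C/C#C[Si](C(C)C)(C(C)C)C(C)C | intermediate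
20 | (1S,6E)-1-[(2R,4S,5R)-4-bromo-5-ethyloxolan-2-yl]-9-[tri(propan-2-yl)silyl]non-6-ene-3,8-diyn-1-ol | CC(C)[Si](C(C)C)(C(C)C)C#C/C=C/CC#CC[C@H](O)[C@H]1C[C@H](Br)[C@@H](CC)O1 | intermediate
21 | (1S,3Z,6E)-1-[(2R,4S,5R)-4-bromo-5-ethyloxolan-2-yl]-9-[tri(propan-2-yl)silyl]nona-3,6-dien-8-yn-1-ol | CC(C)[Si](C(C)C)(C(C)C)C#C/C=C/C/C=C\C[C@H](O)[C@H]1C[C@H](Br)[C@@H](CC)O1 | intermediate
22 | (1S)-1-[(2R,4S,5R)-4-bromo-5-ethyloxolan-2-yl]-2-[(2R,3S)-3-{(2E)-5-[tri(propan-2-yl)silyl]pent-2-en-4-yn-1-yl}oxiran-2-yl]ethan-1-ol | CC(C)[Si](C(C)C)(C(C)C)C#C/C=C/C[C@@H]1O[C@@H]1C[C@H](O)[C@H]2C[C@H](Br)[C@@H](CC)O2 | intermediate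
23 | (1R)-1-[(2R,4S,5R)-4-bromo-5-ethyloxolan-2-yl]-2-[(2R,3S)-3-{(2E)-5-[tri(propan-2-yl)silyl]pent-2-en-4-yn-1-yl}oxiran-2-yl]ethyl 4-nitrobenzoate | CC(C)[Si](C(C)C)(C(C)C)C#C/C=C/C[C@@H]1O[C@@H]1C[C@@H](OC(=O)c3ccc(cc3)[N+](=O)[O-])[C@H]2C[C@H](Br)[C@@H](CC)O2 | intermediate
24 | (1R)-1-[(2R,4S,5R)-4-bromo-5-ethyloxolan-2-yl]-2-[(2R,3S)-3-{(2E)-5-[tri(propan-2-yl)silyl]pent-2-en-4-yn-1-yl}oxiran-2-yl]ethan-1-ol | CC(C)[Si](C(C)C)(C(C)C)C#C/C=C/C[C@@H]1O[C@@H]1C[C@@H](O)[C@H]2C[C@H](Br)[C@@H](CC)O2 | intermediate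
25 | {(3E)-5-[(2S,3R)-3-{(2S)-2-bromo-2-[(2R,4S,5R)-4-bromo-5-ethyloxolan-2-yl]ethyl}oxiran-2-yl]pent-3-en-1-yn-1-yl}tri(propan-2-yl)silane | CC(C)[Si](C(C)C)(C(C)C)C#C/C=C/C[C@@H]1O[C@@H]1C[C@H](Br)[C@H]2C[C@H](Br)[C@@H](CC)O2 | intermediate
26 | (2R,3S,5R)-3-bromo-5-[(1S)-1-bromo-2-{(2R,3S)-3-[(2E)-pent-2-en-4-yn-1-yl]oxiran-2-yl}ethyl]-2-ethyloxolane | C#C/C=C/C[C@@H]1O[C@@H]1C[C@H](Br)[C@H]2C[C@H](Br)[C@@H](CC)O2 | target

Total step count: 19. Longest linear sequence: 14 steps (6 → 26: steps 5 and 7–19); steps 1–4 and step 6 are side branches.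

Steps most likely to fail

Step 18. As the C9 oxyphosphonium ion leaves at 60 °C, the neighbouring oxolane oxygen may participate (ring expansion or loss of inversion), and bromide may open the cis-epoxide. The fallback sets out from 24: chloromethanesulfonyl chloride and 2,6-lutidine give the C9 chloromethanesulfonate F1, a sulfonate that ionises poorly, and tetrabutylammonium bromide in toluene displaces it by SN2 with inversion. This replaces phosphonium activation by a sulfonate ester and returns to the route at 25.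

Step 15. Facial selectivity may be poor if the equatorial preference in the vanadate chair is small, and the Lewis-acidic metal may promote 5-endo attack of the C9 hydroxyl on the new epoxide. The fallback sets out from 21: Boc2O and DMAP give the tert-butyl carbonate F2, and IBr at −85 °C induces iodocarbonate cyclisation to the 4,6-cis cyclic iodocarbonate F3, in which the carbonyl oxygen has added to C7 anti to the iodonium ion of the Z-alkene. K2CO3 in methanol then cleaves the carbonate and closes the epoxide by displacement of iodide at C6, returning to the route at 22.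

Step 13. Metalation or base-induced propargyl–allenyl isomerisation at the doubly activated C5 methylene of 5 may compete with clean acetylide formation and consume the nucleophile. The fallback sets out from 18: the oxirane is opened in the same way with the robust lithium (trimethylsilyl)acetylide and BF3·OEt2 to give the silylated homopropargylic alcohol F4, which still forms C7–C8. K2CO3 in methanol then gives the terminal alkyne F5, and copper(I)-mediated coupling with allylic bromide 4 (CuI, NaI, Cs2CO3, DMF), which needs no organolithium, installs the skipped enyne at C5–C6 and returns to the route at 20.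

Further compounds
F1 | step 18 | (1R)-1-[(2R,4S,5R)-4-bromo-5-ethyloxolan-2-yl]-2-[(2R,3S)-3-{(2E)-5-[tri(propan-2-yl)silyl]pent-2-en-4-yn-1-yl}oxiran-2-yl]ethyl chloromethanesulfonate | CC(C)[Si](C(C)C)(C(C)C)C#C/C=C/C[C@@H]1O[C@@H]1C[C@@H](OS(=O)(=O)CCl)[C@H]2C[C@H](Br)[C@@H](CC)O2
F2 | step 15 | tert-butyl (1S,3Z,6E)-1-[(2R,4S,5R)-4-bromo-5-ethyloxolan-2-yl]-9-[tri(propan-2-yl)silyl]nona-3,6-dien-8-yn-1-yl carbonate | CC(C)[Si](C(C)C)(C(C)C)C#C/C=C/C/C=C\C[C@H](OC(=O)OC(C)(C)C)[C@H]1C[C@H](Br)[C@@H](CC)O1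
F3 | step 15 | (4S,6R)-4-[(2R,4S,5R)-4-bromo-5-ethyloxolan-2-yl]-6-{(1R,3E)-1-iodo-6-[tri(propan-2-yl)silyl]hex-3-en-5-yn-1-yl}-1,3-dioxan-2-one | CC(C)[Si](C(C)C)(C(C)C)C#C/C=C/C[C@@H](I)[C@H]1C[C@H](OC(=O)O1)[C@H]2C[C@H](Br)[C@@H](CC)O2
F4 | step 13 | (1S)-1-[(2R,4S,5R)-4-bromo-5-ethyloxolan-2-yl]-4-(trimethylsilyl)but-3-yn-1-ol | C[Si](C)(C)C#CC[C@H](O)[C@H]1C[C@H](Br)[C@@H](CC)O1
F5 | step 13 | (1S)-1-[(2R,4S,5R)-4-bromo-5-ethyloxolan-2-yl]but-3-yn-1-ol | C#CC[C@H](O)[C@H]1C[C@H](Br)[C@@H](CC)O1
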